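The vessel in south receives its first end groups over 25 h, so I did not read that flask on the wall clock.

| flask | first end groups | second end groups | remark | time |
|---|---|---|---|---|
| autumn | 0.40 M | 1 equiv | run made earlier |  |
| noon | 0.40 M | 0.50 equiv | run made earlier |  |
| dawn | 0.40 M | 0.75 equiv | run made earlier |  |
| south | 0.40 M (fed, over 25 h) | 1.00 equiv | all else is in the flask from the start; the feed brings no volume worth counting | 30 h |
| north-west | 0.40 M | 1.00 equiv (fed, over 25 h) | all else is in the flask from the start; the feed brings no volume worth counting | 30 h |
| west | 0.40 M | 1.00 equiv | everything together at the start | 30 h |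

| run | time / h | side product / % | links / % |
|---|---|---|---|
| autumn | 6.00 | 34.8 | 43.6 |
| autumn | 12.0 | 47.9 | 33.7 |
| autumn | 20.0 | 59.7 | 26.3 |
| autumn | 25.0 | 64.0 | 22.8 |
| autumn | 30.0 | 67.7 | 19.4 |
| noon | 8.00 | 35.5 | 22.1 |
| noon | 15.0 | 52.4 | 16.1 |
| noon | 20.0 | 59.4 | 12.2 |
| noon | 30.0 | 68.2 | 8.7 |
| noon | 40.0 | 72.5 | 7.5 |
| dawn | 3.00 | 20.1 | 41.9 |
| dawn | 5.00 | 29.5 | 35.9 |
| dawn | 10.0 | 44.5 | 31.0 |
| dawn | 20.0 | 63.9 | 19.6 |
| dawn | 40.0 | 76.0 | 12.4 |

(scatter of a reading: 1 percentage point)

* the flask that comes out highest in amount of side product, in percent of the first end groups charged; "all alike" if 1.5 percentage points covers them all (south / north-west / west / all alike)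
* amount of side product at the end, in percent of the first end groups charged, south
* amount of side product at the end, in percent of the first end groups charged, north-west
* amount of side product at the end, in percent of the first end groups charged, west

- percent here means first end groups units held: one side product counts as two

South holds in the end the charges of autumn, so I let the autumn curve serve for it. I took its rate to go with a·l, free first end groups times links, as fractions of the charge. During the feed in south, I assumed a and l each grow with the fraction fed, f, so the rate goes with f times f. Averaged over the feed, that counts a third of each feed hour, and every later hour counts in full: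

clock = 25 h/3 + (30 h − 25 h) = 13.3 h

This clock, an equivalent batch time, is 0.443 of the wall time. Autumn read at the clock, between 12.0 h and 20.0 h, gave me 49.9% for south. West has autumn's charge, so I took 67.7%. North-west holds its first end groups from the start, so I gave it no clock and placed it between them.

The forecast named west, with south 47%, north-west 65.5% and west 67.5%: “Feeding A keeps free A low, so south lags badly”. My south stood above its figure.

The flasks gave south 48.5%, north-west 64.4% and west 69.2%, so west came highest.

    first end groups + second end groups ⇌ links + by-product (K = 2.71, k = 1.95 M⁻¹ h⁻¹)
    first end groups + links → side product (k = 0.434 M⁻¹ h⁻¹)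
    first end groups → decomposition product (k = 0.00130 h⁻¹)

South's clock had read 49.9% against 48.5%. The neighbouring flask is south with 1.6 M of first end groups, the equivalents and the time held. I multiplied the clock by the concentration ratio, 4.00, which gave 53.3 h, later than the last autumn reading, 67.7% at 30.0 h. So I looked for the neighbouring flask above that level. The neighbouring flask ended with 75.8% as side product.

The numbers in the tables stem from a simulated flask from invented constants, noise included.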